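The enedione ring (C1 carries the coumarin, then C2–H, C3=O, C4(OH)(prenyl), C5H2, C6=O) is cut at C2–C3 and C4–C5, the two ring bonds that flank the vicinally oxygenated pair C3/C4. The key step exploits this pair: at the dicarbonyl level its two carbonyl carbons act as the two-atom partner of a ruthenium-catalysed, hydrogen-borrowing [4+2] cycloaddition. In one operation an acyclic α-hydroxy ketone and a 2-siloxy-3-coumarinyl butadiene are joined, the carbocycle is closed and the tertiary carbinol is built, with C6 left masked as silyl enol ether and C3 as a temporary carbinol that relays the chirality. Two oxidations finish the target.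

Key step: step 6

Assumption: the sense of induction of the biaryl bisphosphine cannot be derived from precedent, so the ligand enantiomer that furnishes the drawn series, as judged from the first run, is the one taken; ring atoms in the Why lines carry the target numbering of the overview.

Step 1
Reactants: 1 2-hydroxy-4-methoxybenzaldehyde; 2 α-angelica lactone (5-methylfuran-2(3H)-one)
Product: 4 7-methoxy-3-(2-oxopropyl)-2H-chromen-2-one, via arylidene lactone 3 (not isolated)
Conditions: Et3N (cat.), EtOH, reflux
Reagents that add atoms: none
Why: Knoevenagel-type condensation at the acidic ring CH2 of the butenolide gives 3, whose enol-ester carbonyl is then attacked by the ortho phenol (translactonisation), which releases the enol as the methyl ketone and closes the coumarin.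

Step 2
Reactants: 4 7-methoxy-3-(2-oxopropyl)-2H-chromen-2-one
Product: 5 7-methoxy-3-(3-oxobut-1-en-2-yl)-2H-chromen-2-one
Conditions: (CH2O)n, iPr2NH·CF3CO2H, THF, reflux
Reagents that add atoms: formaldehyde (as paraformaldehyde), C=O
Why: Mannich condensation and elimination (α-methylenation) should take place at the CH2 flanked by coumarin and ketone, which is by far the more acidic and more easily enolised α-position.

Step 3
Reactants: 5 7-methoxy-3-(3-oxobut-1-en-2-yl)-2H-chromen-2-one
Product: 6 3-[3-(tert-butyldimethylsilyloxy)buta-1,3-dien-2-yl]-7-methoxy-2H-chromen-2-one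
Conditions: TBSOTf, Et3N, CH2Cl2, 0 °C
Reagents that add atoms: tert-butyldimethylsilyl trifluoromethanesulfonate, CC(C)(C)[Si](C)(C)OS(=O)(=O)C(F)(F)F
Why: Soft enolisation and O-silylation; the methyl group is the only enolisable position of 5, so the cross-conjugated 2-siloxy diene is the only possible silyl enol ether.

Step 4
Reactants: 7 glycidol (racemic); 8 2-methylprop-1-enylmagnesium bromide (2.2 equiv)
Product: 9 5-methylhex-4-ene-1,2-diol (racemic)
Conditions: CuI (10 mol%), THF, −30 to 0 °C; aq NH4Cl
Reagents that add atoms: none
Why: Copper-catalysed SN2 opening of the epoxide at its CH2 by an alkenyl Grignard reagent builds the prenyl chain without the transposition of allyl metals, and the carbinol stereocenter is irrelevant because steps 5 and 6 erase it.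

Step 5
Reactants: 9 5-methylhex-4-ene-1,2-diol
Product: 10 1-hydroxy-5-methylhex-4-en-2-one
Conditions: [(neocuproine)Pd(OAc)]2(OTf)2 (3 mol%), 1,4-benzoquinone, MeCN/H2O, 23 °C
Reagents that add atoms: none
Why: Chelation-directed chemoselective oxidation of a vicinal diol at its secondary carbinol by a cationic divalent palladium catalyst (β-hydride elimination from the chelated diolate), in which the hindered trisubstituted alkene should not undergo oxypalladation.

Step 6
Reactants: 6 3-[3-(tert-butyldimethylsilyloxy)buta-1,3-dien-2-yl]-7-methoxy-2H-chromen-2-one; 10 1-hydroxy-5-methylhex-4-en-2-one (1.5 equiv)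
Product: 12 3-[(4R,5S)-2-(tert-butyldimethylsilyloxy)-4,5-dihydroxy-4-(3-methylbut-2-enyl)cyclohex-1-enyl]-7-methoxy-2H-chromen-2-one (cis-diol), via keto aldehyde 11 (not isolated)
Conditions: Ru3(CO)12 (3 mol%), MeO-BIPHEP (9 mol%, the enantiomer that delivers the (4R,5S)-diol), PhMe, 130 °C, sealed tube
Reagents that add atoms: none
Why: Proposed new method: zerovalent ruthenium borrows hydrogen from ketol 10 to give keto aldehyde 11, couples its aldehyde carbon oxidatively with the CH2 terminus on the coumarinyl side of diene 6 (bond C2–C3) to a 2-siloxyallyl ruthenium alkoxide, lets the remaining allyl terminus add to the neighbouring ketone (bond C4–C5) and then returns the hydrogen, which frees diol 12 and the catalyst. The closest known reaction type is the Ru3(CO)12/phosphine transfer-hydrogenative [4+2] cycloaddition of dienes with 1,2-diols, α-ketols or 1,2-diones, established with achiral phosphines such as BIPHEP, and the new element is asymmetric induction by an atropisomeric analogue of the same bite angle. The one ring that is closed, the six-membered carbocycle, forms by intramolecular carbonyl allylation within the metallacycle, formally a [4+2] in which the two carbonyl carbons are the two-atom partner. C3 is set in the oxidative coupling inside the twofold-symmetric pocket of the ligand, and C4 is set relative to it because both oxygens stay bound to the same ruthenium, which forces a cis diol, so the temporary C3 carbinol relays the ligand chirality to the fully substituted centre. The step needs the pairing aldehyde carbon/C2 and ketone carbon/C5, which is secured by the less hindered, more electrophilic aldehyde reacting first and by the aryl-substituted half of the diene being the better π-acceptor for the electron-rich metal than the silyl enol ether half, whose CH2 then reacts as the enolate-like allyl terminus. The trisubstituted prenyl and coumarin 3,4-double bonds should bind too weakly to compete, and the reactive, enolisable 11 is present only in traces.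

Step 7
Reactants: 12 cis-diol
Product: 13 3-[(4R)-2-(tert-butyldimethylsilyloxy)-4-hydroxy-4-(3-methylbut-2-enyl)-5-oxocyclohex-1-enyl]-7-methoxy-2H-chromen-2-one
Conditions: IBX, DMSO, 23 °C
Reagents that add atoms: none
Why: IBX oxidation turns the secondary carbinol of a 1,2-diol into the α-ketol without glycol cleavage, which erases the temporary C3 stereocenter while the non-oxidisable tertiary carbinol C4, the silyl enol ether and the alkenes should survive at room temperature.

Step 8
Reactants: 13 α-ketol silyl enol ether
Product: 14 3-[(4R)-4-hydroxy-4-(3-methylbut-2-enyl)-3,6-dioxocyclohex-1-enyl]-7-methoxy-2H-chromen-2-one (target)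
Conditions: Pd(OAc)2 (1.05 equiv), MeCN, 23 °C
Reagents that add atoms: none
Why: Saegusa–Ito oxidation (silyl enol ether to palladium enolate at C1, β-hydride elimination of the doubly activated C2–H) unmasks C6=O and sets the C1=C2 double bond at room temperature without added base, so the β-hydroxy ketone should not dehydrate, and C4 carries no hydrogen and cannot epimerise.

Compound list
1 | 2-hydroxy-4-methoxybenzaldehyde | COc1ccc(C=O)c(O)c1 | starting material
2 | α-angelica lactone (5-methylfuran-2(3H)-one) | CC1=CCC(=O)O1 | starting material
3 | 3-(2-hydroxy-4-methoxybenzylidene)-5-methylfuran-2(3H)-one | CC1=CC(=Cc2ccc(OC)cc2O)C(=O)O1 | intermediate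
4 | 7-methoxy-3-(2-oxopropyl)-2H-chromen-2-one | COc1ccc2cc(CC(C)=O)c(=O)oc2c1 | intermediate
5 | 7-methoxy-3-(3-oxobut-1-en-2-yl)-2H-chromen-2-one | COc1ccc2cc(C(=C)C(C)=O)c(=O)oc2c1 | intermediate
6 | 3-[3-(tert-butyldimethylsilyloxy)buta-1,3-dien-2-yl]-7-methoxy-2H-chromen-2-one | COc1ccc2cc(C(=C)C(=C)O[Si](C)(C)C(C)(C)C)c(=O)oc2c1 | intermediate
7 | glycidol (racemic) | OCC1CO1 | starting material
8 | 2-methylprop-1-enylmagnesium bromide | CC(C)=C[Mg]Br | starting material
9 | 5-methylhex-4-ene-1,2-diol (racemic) | CC(C)=CCC(O)CO | intermediate
10 | 1-hydroxy-5-methylhex-4-en-2-one | CC(C)=CCC(=O)CO | intermediate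
11 | 5-methyl-2-oxohex-4-enal | CC(C)=CCC(=O)C=O | intermediate
12 | 3-[(4R,5S)-2-(tert-butyldimethylsilyloxy)-4,5-dihydroxy-4-(3-methylbut-2-enyl)cyclohex-1-enyl]-7-methoxy-2H-chromen-2-one | COc1ccc2cc(C3=C(O[Si](C)(C)C(C)(C)C)C[C@](O)(CC=C(C)C)[C@@H](O)C3)c(=O)oc2c1 | intermediate
13 | 3-[(4R)-2-(tert-butyldimethylsilyloxy)-4-hydroxy-4-(3-methylbut-2-enyl)-5-oxocyclohex-1-enyl]-7-methoxy-2H-chromen-2-one | COc1ccc2cc(C3=C(O[Si](C)(C)C(C)(C)C)C[C@](O)(CC=C(C)C)C(=O)C3)c(=O)oc2c1 | intermediate
14 | 3-[(4R)-4-hydroxy-4-(3-methylbut-2-enyl)-3,6-dioxocyclohex-1-enyl]-7-methoxy-2H-chromen-2-one | COc1ccc2cc(C3=CC(=O)[C@@](O)(CC=C(C)C)CC3=O)c(=O)oc2c1 | target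

Total step count: 8. Longest linear sequence: 6 (steps 1, 2, 3, 6, 7, 8).

Steps most likely to fail

Step 6. Enantiofacial discrimination in the oxidative coupling may be weak at 130 °C, so the ligand chirality would be passed on only in part. The fallback sets out from 6 and 10. It runs the cycloaddition in its established racemic form with Ru3(CO)12 and achiral BIPHEP, which gives 12 together with its mirror image, the (4S,5R)-diol F1. Candida antarctica lipase B and vinyl acetate in MTBE then acylate only the (5R)-carbinol. This follows the empirical size rule for lipase acylation of secondary alcohols, with the quaternary C4 side as the large group and the CH2 side as the medium group. The product is the monoacetate F2, and unreacted 12 is separated by chromatography, where the route is rejoined at 12.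

Step 8. Transmetalation of the hindered tetrasubstituted silyl enol ether may be slow, and acetic acid or palladium may promote dehydration of the β-hydroxy ketone once C6 is unmasked. The fallback sets out from 13. PhSeCl in CH2Cl2 at −78 °C selenenylates the silyl enol ether at C1 to the α-phenylselanyl diketone F3. NaIO4/NaHCO3 in aqueous THF at 0 °C then forms the selenoxide, which eliminates in a syn fashion towards C2–H and gives 14.

Step 5. The cationic palladium may engage the alkene, the β,γ-double bond may migrate into conjugation, or the ketol may be over-oxidised. The fallback sets out from 8, which opens commercial tert-butyldimethylsilyl glycidyl ether under CuI catalysis to the secondary alcohol F4. Dess–Martin periodinane gives the silyloxy ketone F5, and HF·pyridine in THF removes the silyl group to come back at 10.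

Further compounds
F1 | step 6 | 3-[(4S,5R)-2-(tert-butyldimethylsilyloxy)-4,5-dihydroxy-4-(3-methylbut-2-enyl)cyclohex-1-enyl]-7-methoxy-2H-chromen-2-one | COc1ccc2cc(C3=C(O[Si](C)(C)C(C)(C)C)C[C@@](O)(CC=C(C)C)[C@H](O)C3)c(=O)oc2c1
F2 | step 6 | (5R)-monoacetate of F1 | COc1ccc2cc(C3=C(O[Si](C)(C)C(C)(C)C)C[C@@](O)(CC=C(C)C)[C@H](OC(C)=O)C3)c(=O)oc2c1
F3 | step 8 | 3-[(4R)-4-hydroxy-4-(3-methylbut-2-enyl)-3,6-dioxo-1-(phenylselanyl)cyclohexyl]-7-methoxy-2H-chromen-2-one | COc1ccc2cc(C3([Se]c4ccccc4)CC(=O)[C@@](O)(CC=C(C)C)CC3=O)c(=O)oc2c1
F4 | step 5 | 1-(tert-butyldimethylsilyloxy)-5-methylhex-4-en-2-ol | CC(C)=CCC(O)CO[Si](C)(C)C(C)(C)C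
F5 | step 5 | 1-(tert-butyldimethylsilyloxy)-5-methylhex-4-en-2-one | CC(C)=CCC(=O)CO[Si](C)(C)C(C)(C)C
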